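I decided to read these flasks by one clock taken straight from the readings, and to believe a step only where that clock stopped fitting.

| setting | ochre | red | grey | amber | green |
|---|---|---|---|---|---|
| G | 0.0800 M | 0.0320 M | 0.120 M | 0.0800 M | 0.0800 M |
| L | 0.240 M | 0.192 M | 0.240 M | 0.480 M | 0.840 M |
| time |  |  |  |  | 49 h |

| run | time / h | [E] / M |
|---|---|---|
| ochre run | 2.0 | 0.0061 |
| ochre run | 3.7 | 0.0095 |
| ochre run | 7.1 | 0.0151 |
| ochre run | 14 | 0.0224 |
| ochre run | 26 | 0.0293 |
| ochre run | 49 | 0.0334 |
| red run | 2.0 | 0.0023 |
| red run | 3.7 | 0.0045 |
| red run | 7.1 | 0.0058 |
| red run | 14 | 0.0094 |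
| red run | 26 | 0.0117 |
| red run | 49 | 0.0137 |
| grey run | 2.0 | 0.0081 |
| grey run | 3.7 | 0.0138 |
| grey run | 7.1 | 0.0218 |
| grey run | 14 | 0.0344 |
| grey run | 26 | 0.0438 |
| grey run | 49 | 0.0501 |
| amber run | 2.0 | 0.0059 |
| amber run | 3.7 | 0.0098 |
| amber run | 7.1 | 0.0152 |
| amber run | 14 | 0.0222 |
| amber run | 26 | 0.0277 |
| amber run | 49 | 0.0319 |

(readings scatter by 4 × 10⁻⁴ M)

- reaction order in [L] at the outset, round the charge of the ochre run, defined at two percent of the G turned into E
- reaction order in [G] at the outset, round the charge of the ochre run, defined at two percent of the G turned into E (one fixed amount of E, the same in the runs compared)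
- E in the green run at 49 h, as a share of the G charged

- Overall: G + L -> E.
- Constant volume, constant temperature.
- "The second partner" is L.
- An order is taken over about fifteen percent of the charge, up and down.

The ochre run turned 7.62% of its G into E by 2.0 h, so the opening lifetime of G, the time to turn the whole charge at that first pace, was 26.2 h. The same sum gave 29.6 h for grey, which held 1.50 times the G of ochre at the same L, and 27.8 h for red, whose L differed from ochre's as well as its G, and the grey reading pointed to an order near one in G. I doubted this, since the scatter is 17.4% of the first red reading. But at 14 h the shares were 28.0%, 29.4% and 28.7% in ochre, red and grey, with a scatter of 1.2 percentage points on red, so the estimate stood.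

The amber run, with twice the L of ochre, gave a lifetime of 27.1 h, and L seemed to do nothing. That did not convince me either: the amber to ochre ratio carries 9.27% of scatter, which on a doubling leaves the order in L open by 0.134 either way.

Then I counted lifetimes. The green run's 49 h is 1.87 of the lifetimes read in ochre, and a first-order decay of G over that count turns 84.6% of the charge. Yet the ochre run, over the same time, read 41.8%, less than the clock gives, so I could not take the count as the green answer.

The forecast put the order in L at 0 (−0.1 to 0.12), the order in G at 0.97 (0.8 to 1.1), and the green share at 37% (33.5% to 39.5%), on the ground of “a slow L-dependent loss”.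

The flask gave 1.0 in G and 38.4% for green, both inside those ranges. The order in L came to 0.18, above the forecast's high end: amber ran 1.1 times ochre at equal E made.

    G + L ⇌ Q, settled at all times (26.20 M⁻¹)
    G + L → E (1.343 M⁻¹ h⁻¹)
    E + L → J (0.5832 M⁻¹ h⁻¹)
    2 L → Yx (0.5688 M⁻¹ h⁻¹)

On my clock the green run's 1.87 lifetimes gave 84.6%, and the flask gave 38.4%, which is 46 points less. The main reason is the conversion of E + L into J. The green run repeated without that step gave 72.9%, which is 35 points above the real flask and 12 points under the same count.

The readings were generated by integration for substances that don't exist; scatter was added.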